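The flavonol is disconnected at C4–C4a, so that ring C is closed by forming a carbon–carbon bond instead of the usual bond to oxygen. In one operation an intramolecular Friedel–Crafts acylation joins the acyl carbon of a β-aryloxy-α-alkoxycinnamic acid to C4a of ring A, the only unsubstituted carbon next to the O1 ether oxygen and one that is ortho to the C5 oxygen and para to the C7 oxygen. The precursor is an (E)-acrylic acid that already carries O1, the C2 aryl group, the C3 oxygen (as benzyl ether), the C8 prenyl group and both ring A methoxy groups; one BCl3 treatment then frees O3, O4' and O5.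

Key step: step 6

Remarks on the chemistry:
- O3 and O4' are carried as benzyl ethers and O5 as the methyl ether peri to the C4 carbonyl. A single Lewis acid at low temperature should then free all three and leave the unchelated C7 methyl ether, which avoids forcing cleavage of a C3 methyl ether next to the prenyl group and a separate deallylation.
- Compounds 4 and 5 are assumed to be commercial.
- Compound 6 is racemic at C2 and loses that centre in step 3.
- Alkenes 7 to 10 are drawn as the E isomers (ester or acyl group cis to the oxygen on C3). Any Z isomer carried along should converge in step 6.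

Step 1
Reactants: 1 3,5-dimethoxyphenol; 2 1-bromo-3-methylbut-2-ene (prenyl bromide)
Product: 3 3,5-dimethoxy-2-(3-methylbut-2-en-1-yl)phenol
Conditions: NaH (1.05 eq), toluene, 0 °C → rt; then 2 (1.0 eq), rt
Reagents that add atoms: none
Why: C-alkylation of an ambident phenoxide, in which the tight sodium ion pair in toluene should direct the prenyl group to an ortho carbon (both ortho positions are equivalent by symmetry) in preference to oxygen or to the hindered para carbon between the two methoxy groups, the O-prenyl ether and unchanged 1 being separable.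

Step 2
Reactants: 4 methyl 2-(benzyloxy)acetate; 5 4-(benzyloxy)benzoyl chloride
Product: 6 methyl 2-(benzyloxy)-3-[4-(benzyloxy)phenyl]-3-oxopropanoate (racemic)
Conditions: 4 (2.1 eq), LiN(SiMe3)2 (2.1 eq), THF, −78 °C; then 5 (1.0 eq), −78 → −20 °C; aq. NH4Cl
Reagents that add atoms: none
Why: Claisen-type C-acylation of a preformed lithium ester enolate by an aroyl chloride, in which the second equivalent of enolate deprotonates the more acidic β-keto ester as it forms and so prevents double acylation; the new C2 centre is racemic and disappears in step 3.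

Step 3
Reactants: 6 methyl 2-(benzyloxy)-3-[4-(benzyloxy)phenyl]-3-oxopropanoate
Product: 7 methyl (E)-2-(benzyloxy)-3-[4-(benzyloxy)phenyl]-3-{[(trifluoromethyl)sulfonyl]oxy}prop-2-enoate
Conditions: NaH (1.1 eq), Et2O, 0 °C; then Tf2O (1.1 eq), −78 → 0 °C
Reagents that add atoms: trifluoromethanesulfonic anhydride, O=S(=O)(OS(=O)(=O)C(F)(F)F)C(F)(F)F
Why: O-sulfonylation of a β-keto ester enolate (enol triflate formation), in which the chelated sodium enolate in a weakly coordinating solvent should place the triflate cis to the ester group and so give the E isomer.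

Step 4
Reactants: 3 3,5-dimethoxy-2-(3-methylbut-2-en-1-yl)phenol; 7 methyl (E)-2-(benzyloxy)-3-[4-(benzyloxy)phenyl]-3-{[(trifluoromethyl)sulfonyl]oxy}prop-2-enoate
Product: 8 methyl (E)-2-(benzyloxy)-3-[4-(benzyloxy)phenyl]-3-[3,5-dimethoxy-2-(3-methylbut-2-en-1-yl)phenoxy]prop-2-enoate
Conditions: Cs2CO3 (1.5 eq), DMF, 0 °C → rt
Reagents that add atoms: none
Why: Nucleophilic vinylic substitution by addition–elimination, in which the caesium phenoxide of 3 adds to the β-carbon of the ester-activated enol triflate and triflate is expelled, normally with retention, so that the aryloxy group should end up cis to the ester (E).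

Step 5
Reactants: 8 methyl (E)-2-(benzyloxy)-3-[4-(benzyloxy)phenyl]-3-[3,5-dimethoxy-2-(3-methylbut-2-en-1-yl)phenoxy]prop-2-enoate
Product: 9 (E)-2-(benzyloxy)-3-[4-(benzyloxy)phenyl]-3-[3,5-dimethoxy-2-(3-methylbut-2-en-1-yl)phenoxy]prop-2-enoic acid (carboxyl cis to aryloxy)
Conditions: LiOH (3 eq), THF/MeOH/H2O, 40 °C; then dilute HCl to pH 4, 0 °C
Reagents that add atoms: lithium hydroxide, [Li+].[OH-]
Why: Saponification of the methyl ester by hydroxide attack at the acyl carbon, in which the tetrasubstituted, donor-substituted β-carbon should resist conjugate displacement of the aryloxide and the cold, mild acidification avoids hydrolysis of the enol ether.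

Step 6
Reactants: 9 (E)-2-(benzyloxy)-3-[4-(benzyloxy)phenyl]-3-[3,5-dimethoxy-2-(3-methylbut-2-en-1-yl)phenoxy]prop-2-enoic acid
Product: 11 3-(benzyloxy)-2-[4-(benzyloxy)phenyl]-5,7-dimethoxy-8-(3-methylbut-2-en-1-yl)-4H-chromen-4-one, via mixed trifluoroacetic anhydride 10 (not isolated)
Conditions: (CF3CO)2O (2 eq), CH2Cl2, 0 °C → rt
Reagents that add atoms: none
Why: Trifluoroacetic anhydride converts acid 9 into the mixed anhydride 10, whose acyl carbon (an acylium stabilised as a ketene-type oxocarbenium by the β-aryloxy oxygen) is attacked by the ring A carbon ortho to the ether oxygen, and loss of a proton restores the arene and gives the pyranone. The closest known reaction type is the intramolecular Friedel–Crafts acylation of β-aryloxycinnamic acids to flavones and of 2-aryloxybenzoic acids to xanthones through mixed trifluoroacetic anhydrides. Ring C is closed as a six-membered ring by 6-exo attack of C4a on the acyl carbon, which forms C4–C4a, and no stereocentre is created. Site selectivity is built into the substrate, because the only unsubstituted carbon next to the ether oxygen is the future C4a (the other ortho carbon carries the prenyl group) and it is ortho to one methoxy group and para to the other; five-membered closure onto ring B or closure onto the unactivated benzyl ring should not compete with this doubly activated position. The carboxyl group must lie cis to the aryloxy group, which step 4 should deliver and which, failing that, rotation about the weakened double bond of the push-pull acylium restores. The prenyl alkene should survive because the only acid present is the trifluoroacetic acid that the reaction itself releases, dilute in CH2Cl2 at 0 °C.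

Step 7
Reactants: 11 3-(benzyloxy)-2-[4-(benzyloxy)phenyl]-5,7-dimethoxy-8-(3-methylbut-2-en-1-yl)-4H-chromen-4-one
Product: 12 isoanhydroicaritin, 3,5-dihydroxy-2-(4-hydroxyphenyl)-7-methoxy-8-(3-methylbut-2-en-1-yl)-4H-chromen-4-one
Conditions: BCl3 (6 eq), C6HMe5 (6 eq), CH2Cl2, −78 → 0 °C; then MeOH, H2O
Reagents that add atoms: none
Why: Lewis-acid ether cleavage, in which BCl3 ionises the two benzyl ethers at low temperature (pentamethylbenzene traps the benzyl cations before they can attack ring A or the prenyl alkene) and, on warming to 0 °C, removes the C5 methyl group as chloromethane through the boron chelate with the C4 carbonyl, whereas the unchelated C7 methyl ether should not be attacked.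

Compound list
1 | 3,5-dimethoxyphenol | COc1cc(O)cc(OC)c1 | starting material
2 | 1-bromo-3-methylbut-2-ene (prenyl bromide) | CC(C)=CCBr | starting material
3 | 3,5-dimethoxy-2-(3-methylbut-2-en-1-yl)phenol | COc1cc(O)c(CC=C(C)C)c(OC)c1 | intermediate
4 | methyl 2-(benzyloxy)acetate | COC(=O)COCc1ccccc1 | starting material
5 | 4-(benzyloxy)benzoyl chloride | O=C(Cl)c1ccc(OCc2ccccc2)cc1 | starting material
6 | methyl 2-(benzyloxy)-3-[4-(benzyloxy)phenyl]-3-oxopropanoate (racemic) | COC(=O)C(OCc1ccccc1)C(=O)c1ccc(OCc2ccccc2)cc1 | intermediate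
7 | methyl (E)-2-(benzyloxy)-3-[4-(benzyloxy)phenyl]-3-{[(trifluoromethyl)sulfonyl]oxy}prop-2-enoate | COC(=O)/C(OCc1ccccc1)=C(\OS(=O)(=O)C(F)(F)F)c1ccc(OCc2ccccc2)cc1 | intermediate
8 | methyl (E)-2-(benzyloxy)-3-[4-(benzyloxy)phenyl]-3-[3,5-dimethoxy-2-(3-methylbut-2-en-1-yl)phenoxy]prop-2-enoate | COC(=O)/C(OCc1ccccc1)=C(\Oc1cc(OC)cc(OC)c1CC=C(C)C)c1ccc(OCc2ccccc2)cc1 | intermediate
9 | (E)-2-(benzyloxy)-3-[4-(benzyloxy)phenyl]-3-[3,5-dimethoxy-2-(3-methylbut-2-en-1-yl)phenoxy]prop-2-enoic acid | OC(=O)/C(OCc1ccccc1)=C(\Oc1cc(OC)cc(OC)c1CC=C(C)C)c1ccc(OCc2ccccc2)cc1 | intermediate (key-step precursor)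
10 | (E)-2-(benzyloxy)-3-[4-(benzyloxy)phenyl]-3-[3,5-dimethoxy-2-(3-methylbut-2-en-1-yl)phenoxy]prop-2-enoic trifluoroacetic anhydride | O=C(OC(=O)C(F)(F)F)/C(OCc1ccccc1)=C(\Oc1cc(OC)cc(OC)c1CC=C(C)C)c1ccc(OCc2ccccc2)cc1 | intermediate (not isolated)
11 | 3-(benzyloxy)-2-[4-(benzyloxy)phenyl]-5,7-dimethoxy-8-(3-methylbut-2-en-1-yl)-4H-chromen-4-one | COc1cc(OC)c2c(=O)c(OCc3ccccc3)c(-c3ccc(OCc4ccccc4)cc3)oc2c1CC=C(C)C | intermediate (key-step product)
12 | isoanhydroicaritin, 3,5-dihydroxy-2-(4-hydroxyphenyl)-7-methoxy-8-(3-methylbut-2-en-1-yl)-4H-chromen-4-one | COc1cc(O)c2c(=O)c(O)c(-c3ccc(O)cc3)oc2c1CC=C(C)C | target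

Total step count: 7. Longest linear sequence: 6 steps (steps 2, 3, 4, 5, 6 and 7, from 4 and 5); the ring A branch adds step 1 and joins at step 4.

Steps most likely to fail

1. Step 6 (key step). The trifluoroacetic acid released may add to the trisubstituted prenyl alkene or start its cationic degradation while the ring closes. The mixed anhydride, deactivated by the β-oxygen, may also ionise too slowly for clean acylation. The fallback takes the acid-sensitive alkene out of the acidic step by carrying a terminal allyl group; it sets out from 1 and 7 and comes back at 11. Phenol 1 is O-allylated (allyl bromide, K2CO3, acetone) to 1,3-dimethoxy-5-(prop-2-en-1-yloxy)benzene F1. Its aromatic Claisen rearrangement (N,N-diethylaniline, 190 °C) should give 3,5-dimethoxy-2-(prop-2-en-1-yl)phenol F2 as a single regioisomer by symmetry. F2 takes the place of 3 under the conditions of step 4 and should give methyl (E)-2-(benzyloxy)-3-[4-(benzyloxy)phenyl]-3-[3,5-dimethoxy-2-(prop-2-en-1-yl)phenoxy]prop-2-enoate F3, and LiOH as in step 5 gives (E)-2-(benzyloxy)-3-[4-(benzyloxy)phenyl]-3-[3,5-dimethoxy-2-(prop-2-en-1-yl)phenoxy]prop-2-enoic acid F4. Trifluoroacetic anhydride, if needed with a catalytic amount of CF3SO3H that a terminal alkene tolerates, closes ring C through the mixed trifluoroacetic anhydride F5 to 3-(benzyloxy)-2-[4-(benzyloxy)phenyl]-5,7-dimethoxy-8-(prop-2-en-1-yl)-4H-chromen-4-one F6. Olefin cross-metathesis with 2-methyl-2-butene (second-generation Grubbs catalyst RuCl2(=CHPh)(PCy3)(H2IMes), CH2Cl2, 40 °C) then turns the allyl group into the prenyl group and returns to 11. The same sequence to F2 is also a regiodefined alternative to the direct prenylation of step 1.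

2. Step 4. The hindered phenoxide may attack the sulfur of the triflate (S–O cleavage, which returns the β-keto ester enolate), or its addition to the crowded, donor-substituted β-carbon may be too slow. The fallback replaces addition–elimination by a metal-catalysed C–O cross-coupling; it sets out from 3 and 7 and comes back at 8. Zerovalent palladium (Pd2(dba)3 with 2-(di-tert-butylphosphino)biphenyl, K3PO4, toluene, 90 °C) inserts into the C–OTf bond of 7, the phenoxide of 3 binds to palladium, and reductive elimination forms the aryl vinyl ether bond at carbon without any attack at sulfur. No new compound is made.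

3. Step 7. BCl3 or the hydrogen chloride formed may hydrochlorinate or degrade the prenyl alkene, or the chelated C5 methyl ether may be cleaved incompletely at the temperature that the alkene tolerates. The fallback carries out the Lewis-acid deprotection before the prenyl group exists; it sets out from 1 and 7, passes through F1 to F6 as described under step 6, and comes back at 12. F6 is treated with BCl3 and pentamethylbenzene as in step 7, which a terminal alkene should withstand, to give 3,5-dihydroxy-2-(4-hydroxyphenyl)-7-methoxy-8-(prop-2-en-1-yl)-4H-chromen-4-one F7. Cross-metathesis of F7 with 2-methyl-2-butene (second-generation Grubbs catalyst RuCl2(=CHPh)(PCy3)(H2IMes), CH2Cl2, 40 °C), which free phenols tolerate, then gives 12.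

Further compounds
F1 | step 6 | 1,3-dimethoxy-5-(prop-2-en-1-yloxy)benzene | C=CCOc1cc(OC)cc(OC)c1
F2 | step 6 | 3,5-dimethoxy-2-(prop-2-en-1-yl)phenol | C=CCc1c(O)cc(OC)cc1OC
F3 | step 6 | methyl (E)-2-(benzyloxy)-3-[4-(benzyloxy)phenyl]-3-[3,5-dimethoxy-2-(prop-2-en-1-yl)phenoxy]prop-2-enoate | COC(=O)/C(OCc1ccccc1)=C(\Oc1cc(OC)cc(OC)c1CC=C)c1ccc(OCc2ccccc2)cc1
F4 | step 6 | (E)-2-(benzyloxy)-3-[4-(benzyloxy)phenyl]-3-[3,5-dimethoxy-2-(prop-2-en-1-yl)phenoxy]prop-2-enoic acid | OC(=O)/C(OCc1ccccc1)=C(\Oc1cc(OC)cc(OC)c1CC=C)c1ccc(OCc2ccccc2)cc1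
F5 | step 6 | (E)-2-(benzyloxy)-3-[4-(benzyloxy)phenyl]-3-[3,5-dimethoxy-2-(prop-2-en-1-yl)phenoxy]prop-2-enoic trifluoroacetic anhydride | O=C(OC(=O)C(F)(F)F)/C(OCc1ccccc1)=C(\Oc1cc(OC)cc(OC)c1CC=C)c1ccc(OCc2ccccc2)cc1
F6 | step 6 | 3-(benzyloxy)-2-[4-(benzyloxy)phenyl]-5,7-dimethoxy-8-(prop-2-en-1-yl)-4H-chromen-4-one | COc1cc(OC)c2c(=O)c(OCc3ccccc3)c(-c3ccc(OCc4ccccc4)cc3)oc2c1CC=C
F0 | step 4 | none | none
F7 | step 7 | 3,5-dihydroxy-2-(4-hydroxyphenyl)-7-methoxy-8-(prop-2-en-1-yl)-4H-chromen-4-one | COc1cc(O)c2c(=O)c(O)c(-c3ccc(O)cc3)oc2c1CC=C
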